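**Retrosynthetic overview**

1. Target 12 ⇒ hydroquinone 11 (oxidation) ⇒ gentisic acid 10 (protodecarboxylation) ⇒ hydroquinone ester 9 (saponification).
2. Key disconnection of 9: bonds C4–C5 and C1–C6 (quinone numbering), by Diels–Alder reaction of the bis(silyloxy)furan 5 with methyl acrylate 6.
3. Feature used: ring atoms C1–C4 with both oxygens and the C2 nonadecyl chain form the skeleton of nonadecylsuccinic anhydride 4; its bis(silyl enol ether) 5 is a furan diene that lacks only C5–C6.
4. 4 ⇒ Alder-ene reaction of nonadec-1-ene 2 with maleic anhydride 1, then hydrogenation.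
5. Ring order: the anhydride ring comes from 1 and is aromatised to the furan in 5; the only ring of the target, the quinone carbocycle, is closed in step 4.

Key step: step 4

Assumption: the target is achiral 2-nonadecyl-1,4-benzoquinone (C19 chain); the racemic centres in 3, 4, 7 and 8 and the alkene geometry in 3 are erased later and are left uncontrolled.

**Route**

Step 1
Reactants: 1 maleic anhydride; 2 nonadec-1-ene
Product: 3 3-[(2E)-nonadec-2-en-1-yl]oxolane-2,5-dione (racemic; E isomer expected to predominate over Z)
Conditions: 2 (1.5 equiv), neat, phenothiazine (cat.), sealed vessel, N2, 200 °C; excess 2 removed by Kugelrohr distillation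
Reagents that add atoms: none
Why: Thermal Alder-ene reaction of a terminal alkene with maleic anhydride as enophile forms the C–C bond at the terminal carbon with shift of the double bond; the new ring stereocentre is racemic and is planarised in step 3.

Step 2
Reactants: 3 3-[(2E)-nonadec-2-en-1-yl]oxolane-2,5-dione
Product: 4 3-nonadecyloxolane-2,5-dione (nonadecylsuccinic anhydride, racemic)
Conditions: H2 (1 atm), 10% Pd/C, dry EtOAc, rt
Reagents that add atoms: none
Why: Heterogeneous catalytic hydrogenation saturates the isolated disubstituted alkene, and the anhydride is inert in an aprotic solvent.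

Step 3
Reactants: 4 3-nonadecyloxolane-2,5-dione
Product: 5 3-nonadecyl-2,5-bis(trimethylsilyloxy)furan
Conditions: Me3SiCl (3 equiv), Et3N (3 equiv), ZnCl2 (cat.), MeCN–toluene, 60 °C, Ar; dilute with dry pentane, filter under Ar, concentrate, use crude
Reagents that add atoms: chlorotrimethylsilane, C[Si](C)(C)Cl
Why: Double soft enolisation and O-silylation of a succinic anhydride, driven by aromatisation to the furan, is the known preparation of 2,5-bis(trimethylsilyloxy)furans; the stereocentre of 4 becomes sp2.

Step 4
Reactants: 5 3-nonadecyl-2,5-bis(trimethylsilyloxy)furan; 6 methyl acrylate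
Product: 9 methyl 2,5-dihydroxy-4-nonadecylbenzoate, via oxanorbornene cycloadduct 7 (not isolated), via cyclohexenedione ester 8 (not isolated)
Conditions: 6 (5 equiv), phenothiazine (cat.), toluene, 25 to 60 °C, Ar; evaporate excess 6; then 1 M HCl, THF, rt
Reagents that add atoms: none
Why: Diels–Alder reaction: furan 5, a cyclic bis(silyl ketene acetal) and therefore a very electron-rich diene, should add to the acrylate in a concerted suprafacial normal-electron-demand [4+2] cycloaddition, the known behaviour of 2,5-bis(trimethylsilyloxy)furans toward electron-poor alkenes. The quinone carbocycle is closed by an intermolecular two-bond annulation in which the former anhydride carbonyl carbons C1 and C4 bond to the acrylate carbons C6 and C5, giving the oxygen-bridged bis(silyl ketal) 7. Aqueous acid removes both silyl groups as hexamethyldisiloxane, the bridge collapses to the cyclohex-2-ene-1,4-dione 8, and this β-keto ester enolises irreversibly to the aromatic hydroquinone 9. The three stereocentres of 7 (two bridgeheads and the ester carbon) form without control as a racemic endo/exo mixture and are all erased on aromatisation, so none needs to be set. The selectivity needed is chemoselectivity for cycloaddition over protodesilylation of the diene, open-chain conjugate addition and acrylate polymerisation, which anhydrous Lewis-acid-free conditions, excess dienophile and a radical inhibitor should secure. Orientation is not critical because either regiochemistry leads to 11 after decarboxylation, but the larger HOMO coefficient at the diene terminus next to the alkyl-bearing carbon should favour the para arrangement of 9.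

Step 5
Reactants: 9 methyl 2,5-dihydroxy-4-nonadecylbenzoate
Product: 10 2,5-dihydroxy-4-nonadecylbenzoic acid
Conditions: 2 M NaOH (degassed), MeOH–THF, Na2S2O4 (cat.), reflux, Ar; then 2 M HCl, 0 °C
Reagents that add atoms: sodium hydroxide, [Na+].[OH-]
Why: Saponification by acyl–oxygen cleavage; exclusion of air and a trace of dithionite protect the hydroquinone phenoxides from oxidation, and acidification liberates the acid.

Step 6
Reactants: 10 2,5-dihydroxy-4-nonadecylbenzoic acid
Product: 11 2-nonadecylbenzene-1,4-diol
Conditions: Cu2O (0.2 equiv), quinoline, 190 °C, Ar; then Et2O, cold 2 M HCl wash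
Reagents that add atoms: none
Why: Copper–quinoline protodecarboxylation of a salicylic-type acid; the ortho hydroxyl and the electron-rich ring ease ipso protonation and loss of CO2, as in the thermal decarboxylation of gentisic acid.

Step 7
Reactants: 11 2-nonadecylbenzene-1,4-diol
Product: 12 2-nonadecylcyclohexa-2,5-diene-1,4-dione
Conditions: Ag2O (2.5 equiv), Na2SO4, Et2O, rt, dark
Reagents that add atoms: none
Why: Two-electron oxidation of a hydroquinone to the p-benzoquinone by Ag2O under neutral anhydrous conditions leaves the alkyl chain untouched.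

**Compound list**

1 | maleic anhydride | O=C1C=CC(=O)O1 | starting material
2 | nonadec-1-ene | CCCCCCCCCCCCCCCCCC=C | starting material
3 | 3-[(2E)-nonadec-2-en-1-yl]oxolane-2,5-dione (racemic, E major) | CCCCCCCCCCCCCCCC/C=C/CC1CC(=O)OC1=O | intermediate
4 | 3-nonadecyloxolane-2,5-dione (racemic) | CCCCCCCCCCCCCCCCCCCC1CC(=O)OC1=O | intermediate
5 | 3-nonadecyl-2,5-bis(trimethylsilyloxy)furan | CCCCCCCCCCCCCCCCCCCc1cc(O[Si](C)(C)C)oc1O[Si](C)(C)C | intermediate
6 | methyl acrylate | C=CC(=O)OC | starting material
7 | methyl 5-nonadecyl-1,4-bis(trimethylsilyloxy)-7-oxabicyclo[2.2.1]hept-5-ene-2-carboxylate (racemic, endo/exo mixture, not isolated) | CCCCCCCCCCCCCCCCCCCC1=CC2(O[Si](C)(C)C)OC1(O[Si](C)(C)C)CC2C(=O)OC | intermediate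
8 | methyl 4-nonadecyl-2,5-dioxocyclohex-3-ene-1-carboxylate (racemic, not isolated) | CCCCCCCCCCCCCCCCCCCC1=CC(=O)C(C(=O)OC)CC1=O | intermediate
9 | methyl 2,5-dihydroxy-4-nonadecylbenzoate | CCCCCCCCCCCCCCCCCCCc1cc(O)c(C(=O)OC)cc1O | intermediate
10 | 2,5-dihydroxy-4-nonadecylbenzoic acid | CCCCCCCCCCCCCCCCCCCc1cc(O)c(C(=O)O)cc1O | intermediate
11 | 2-nonadecylbenzene-1,4-diol | CCCCCCCCCCCCCCCCCCCc1cc(O)ccc1O | intermediate
12 | 2-nonadecylcyclohexa-2,5-diene-1,4-dione | CCCCCCCCCCCCCCCCCCCC1=CC(=O)C=CC1=O | target

**Summary**

Total step count: 7.
Longest linear sequence: 7 steps (1 and 2 to 12).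

**Steps most likely to fail**

Step 4 (key cycloaddition). The cycloaddition may be outrun by protodesilylation of the moisture-sensitive diene, by conjugate addition that stops at an open chain, by cycloreversion of the oxanorbornene before hydrolysis, or by polymerisation of the acrylate. The fallback sets out from 5 and changes the two-carbon partner from an alkene to the alkyne methyl propiolate, so that the ring is delivered at the quinone oxidation level. Cycloaddition in toluene at 25 to 60 °C should give methyl 5-nonadecyl-1,4-bis(trimethylsilyloxy)-7-oxabicyclo[2.2.1]hepta-2,5-diene-2-carboxylate F1, which is not isolated. Mild aqueous acid should collapse it to the quinone ester methyl 4-nonadecyl-3,6-dioxocyclohexa-1,4-diene-1-carboxylate F2. Immediate reduction in a two-phase EtOAc/aqueous Na2S2O4 work-up should give 9, where the route resumes at step 5.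

Step 3 (bis-silylation). The second enolisation may stay incomplete with the waxy, poorly soluble substrate, and the crude, non-distillable trimethylsilyl diene may lose silyl groups through adventitious moisture during isolation. The fallback sets out from 4 and changes the silyl group. Treatment with tert-butyldimethylsilyl triflate and Et3N in CH2Cl2 at 0 °C should give 3-nonadecyl-2,5-bis(tert-butyldimethylsilyloxy)furan F3, which should survive rapid filtration through Et3N-deactivated silica and can be stored. Cycloaddition of F3 with 6 in toluene at 60 to 80 °C should give methyl 1,4-bis(tert-butyldimethylsilyloxy)-5-nonadecyl-7-oxabicyclo[2.2.1]hept-5-ene-2-carboxylate F4. Aqueous HCl in THF should then release 9 through 8, and the route resumes at step 5.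

Step 6 (protodecarboxylation). Loss of CO2 may stay incomplete, and the free hydroquinone may suffer oxidative or thermal degradation at about 190 °C; the same sensitivity threatens the phenoxides in step 5. The fallback sets out from 9 and carries the ring as its dimethyl ether through the harsh steps. Methylation of both phenols (MeI, K2CO3, DMF, 60 °C) should give methyl 2,5-dimethoxy-4-nonadecylbenzoate F5. Saponification (LiOH, THF–MeOH–H2O) should give 2,5-dimethoxy-4-nonadecylbenzoic acid F6. Protodecarboxylation of this ortho-methoxybenzoic acid with catalytic Ag2CO3 and AcOH in DMSO at 120 °C should give 1,4-dimethoxy-2-nonadecylbenzene F7. Oxidative demethylation with (NH4)2Ce(NO3)6 in MeCN–H2O at 0 °C should give the target 12 directly.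

**Further compounds**

F1 | step 4 | methyl 5-nonadecyl-1,4-bis(trimethylsilyloxy)-7-oxabicyclo[2.2.1]hepta-2,5-diene-2-carboxylate | CCCCCCCCCCCCCCCCCCCC1=CC2(O[Si](C)(C)C)OC1(O[Si](C)(C)C)C=C2C(=O)OC
F2 | step 4 | methyl 4-nonadecyl-3,6-dioxocyclohexa-1,4-diene-1-carboxylate | CCCCCCCCCCCCCCCCCCCC1=CC(=O)C(C(=O)OC)=CC1=O
F3 | step 3 | 3-nonadecyl-2,5-bis(tert-butyldimethylsilyloxy)furan | CCCCCCCCCCCCCCCCCCCc1cc(O[Si](C)(C)C(C)(C)C)oc1O[Si](C)(C)C(C)(C)C
F4 | step 3 | methyl 1,4-bis(tert-butyldimethylsilyloxy)-5-nonadecyl-7-oxabicyclo[2.2.1]hept-5-ene-2-carboxylate | CCCCCCCCCCCCCCCCCCCC1=CC2(O[Si](C)(C)C(C)(C)C)OC1(O[Si](C)(C)C(C)(C)C)CC2C(=O)OC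
F5 | step 6 | methyl 2,5-dimethoxy-4-nonadecylbenzoate | CCCCCCCCCCCCCCCCCCCc1cc(OC)c(C(=O)OC)cc1OC
F6 | step 6 | 2,5-dimethoxy-4-nonadecylbenzoic acid | CCCCCCCCCCCCCCCCCCCc1cc(OC)c(C(=O)O)cc1OC
F7 | step 6 | 1,4-dimethoxy-2-nonadecylbenzene | CCCCCCCCCCCCCCCCCCCc1cc(OC)ccc1OC
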